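(The numbers in the tables are calculated with constants of no real substance, and the scatter is random.)

The meeting opened on an impossibility: no rate constant is given, so teal and amber cannot be computed from the possible steps, which are starting material + partner to target + by-product (reversible), partner + by-product to idle adduct (reversible), and starting material + by-product to side product.

| flask | starting material | partner | remark | time |
|---|---|---|---|---|
| north-east | 0.19 M (fed, over 4.0 h) | 0.37 M | run made earlier; the fed solution adds 1.0 times the starting volume |  |
| west | 0.19 M (fed, over 4.0 h) | 0.49 M | run made earlier; the fed solution adds 1.0 times the starting volume |  |
| teal | 0.19 M (fed, over 4.0 h) | 0.280 M | the fed solution adds 1.0 times the starting volume | 10 h |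
| amber | 0.19 M (fed, over 4.0 h) | 0.430 M | the fed solution adds 1.0 times the starting volume | 10 h |

- north-east (time / h: starting material / %, target / %): 0.833: 20.3, 0.7; 2.50: 56.4, 6.0; 5.00: 83.5, 16.0; 8.00: 73.4, 26.4; 10.0: 68.2, 30.6
- west (time / h: starting material / %, target / %): 2.00: 43.9, 5.8; 4.00: 83.8, 16.6; 6.00: 73.4, 25.2; 8.00: 65.3, 33.0; 10.0: 60.2, 37.4

(readings scatter by 0.5 percentage points)

- part of the starting material that has reacted at the end, teal
- part of the starting material that has reacted at the end, amber
- what raising the concentration of partner from its lowest to its highest value here does to the part of the starting material that has reacted (changes below 5 percentage points count as none) (it rises / it falls / no change)

- what is said of by-product includes idle adduct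
- amounts are per litre of the starting volume; all of the dose is in the solution fed
- the numbers in the tables scatter with a standard deviation of 0.5 percentage points
- steps thought possible: starting material + by-product -> side product; partner + by-product <-> idle adduct; starting material + partner <-> target + by-product
- percentages count the whole charge, also what has not yet gone in

The chair noted that the feed, the charge of starting material and the time are the same in these flasks, and that c(partner) is what differs. At 10 h, north-east had reacted 31.8 % of its charge and west 39.8 %.

One member argued that the reacted part should follow c(partner) in proportion, which from north-east gives 42.1 % for west. A second member replied that west read lower than that, by 2.3 percentage points, which is more than the 0.71 points scatter of a difference of two readings, so the proportion was dropped.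

The second member proposed to take the north-east reading as the large known part and to reckon just a small correction for c(partner). The meeting named the partner gain: the change in the reacted share of the charge per molar of c(partner) between the two runs, 0.667 /M.

By our reckoning, teal loses 6 points from the north-east value and ends at 25.8 %, while amber gains 4 points and ends at 35.8 %. A third member warned that amber lies between the runs but teal lies outside them. The step from teal to amber is 10 points, more than the 5 points that counts as a change, so we expected a rise.

The forecast gave 25.3 % for teal, 0.5 points below our figure, 36 % for amber, and "it rises", by way of “A saturating fit through these two points”.

The flask gives 26.3 % for teal and 36.2 % for amber, and on raising c(partner) from its lowest to its highest value here the answer is "it rises", by 9.8 points.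

    starting material + by-product → side product (k = 0.00640 /M/min)
    partner + by-product ⇌ idle adduct, settled at all times (K = 9.80 /M)
    starting material + partner ⇌ target + by-product (K = 0.0990, k = 0.00540 /M/min)

Our reckoning stands 0.50 points below teal and 0.40 points below amber. In a flask like teal with 1.1 M of partner, the same gain gives 80.5 %, but that flask gives 65.8 %, so the correction serves near the runs and not that far away. In teal at 4.80 h, starting material has a half-life of 18 h by the forward rate of its step with partner, shorter than the 14 d by its step with by-product. At 10.0 h in teal, the forward step still uses starting material faster than the side step, with a selectivity factor of 8.2.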